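A charge of 0.0080 M of second nucleophile stands beside 0.150 M of target in the summer run at 120 s, far more than the charge, so the target's books in the five asked flasks are kept in substrate, there the limiting reagent for target.

common to all: substrate 0.50 M

| charge | first nucleophile | second nucleophile | protic impurity | remark | time |
|---|---|---|---|---|---|
| dusk | 0.35 M | 0.0080 M | 0.50 M | run made earlier |  |
| summer | 1.1 M | 0.0080 M | 0.50 M | run made earlier |  |
| south-west | 0.525 M | 0.00800 M | 0.500 M |  | 5.0 min |
| north-west | 0.525 M | 0.0200 M | 0.500 M |  | 5.0 min |
| east | 0.525 M | 0.0600 M | 0.500 M |  | 5.0 min |
| south | 0.525 M | 0.200 M | 0.500 M |  | 5.0 min |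
| south-east | 0.525 M | 0.600 M | 0.500 M |  | 5.0 min |

- dusk (time / s: intermediate / %, target / %, substrate / %): 25.0: 3, 5, 90; 50.0: 6, 8, 84; 80.0: 5, 18, 77; 120: 10, 28, 69
- summer (time / s: intermediate / %, target / %, substrate / %): 10.0: 4, 3, 96; 20.0: 2, 4, 95; 50.0: 2, 11, 86; 120: 5, 30, 63

(each reading ± 2 percentage points)

- the earlier runs were read with a standard deviation of 2 percentage points
- "hardly changes" means that all values lie within two and a half points (for a concentration: within two and a half percent of the largest)

* [intermediate] at the end for south-west, north-west, east, south, south-east, in this order
* how that number moves from the first to the last of them (rises all the way / hardly changes / falls all the way / rises, then falls / falls, then rises)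

The first entry is substrate left. At 120 s the dusk run holds 69% and the summer run 63%, although the first nucleophile charges are 0.35 M and 1.1 M. The substrate step is therefore taken as first order, with a constant kA read as 0.00347 s⁻¹, and south-west is reckoned to keep 0.176 M at the end.

The second entry is intermediate. Made by that step and taken by first nucleophile, it is taken to settle into a quasi-steady state, in which the standing ratio K, intermediate times first nucleophile over substrate, stays constant. From the second row on, the dusk run reads 0.0237 M and the summer run 0.0378 M, so K is read as 0.0308 M, with the scatter of those readings.

The third entry, target, takes what remains and spends first nucleophile mole for mole, so in south-west first nucleophile stands 0.201 M above the intermediate. Solving K for these south-west books gives 0.0241 M of intermediate, target 0.299 M, and first nucleophile 0.226 M. The intermediate lives about 39.3 s at that level, short against 5.0 min, so the steady picture holds. Taken mole for mole, the south-west charge of second nucleophile comes to 1.60% of the substrate charged.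

A larger charge can enter as a second consumer of intermediate. Both earlier runs carry 0.0080 M, so its reactivity stays unread. Taken as equal to the first nucleophile's, the crossing, where the charge of second nucleophile matches the reckoned first nucleophile, lies near 0.226 M, above east's 0.0600 M and below south-east's 0.600 M. The reckoning therefore commits to a row that starts at 0.0241 M and falls all the way, slowly at first.

The forecast gave 0.026 M, 0.04 M, 0.03 M, 0.022 M and 0.02 M, rises, then falls, with more second nucleophile “giving a small maximum”.

    first nucleophile + intermediate → target (k = 0.120 L mol⁻¹ s⁻¹)
    second nucleophile + protic impurity → quenched reagent (k = 0.0230 L mol⁻¹ s⁻¹)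
    substrate → intermediate (k = 0.00360 s⁻¹)
    second nucleophile + intermediate → other capture product (k = 0.310 L mol⁻¹ s⁻¹)

The flask gives 0.0236 M, 0.0232 M, 0.0220 M, 0.0185 M and 0.00992 M: falls all the way. At the end of south-east, other capture product holds 33.3% of the substrate charged, beside 30.8% as target. With the amounts standing there, second nucleophile is counted among the consumers at 2.58 times the weight of first nucleophile, and K times substrate over that sum gives 0.0100 M, where south-east holds 0.00992 M.

The earlier runs and the new flask were generated by integration with made-up constants, and the scatter is random.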